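## Analysis of the target

The target is a (2S)-flavanone, C25H28O6. Ring A is a phloroglucinol unit fused through C4a and C8a to the dihydropyranone ring C, and ring B is a resorcinol unit on C2. Each aromatic ring carries one 3-methylbut-2-enyl (prenyl) group, at C6 and at C5'. C2 is the only stereocentre, so no relative configuration has to be set, but it is benzylic, bonded to O1 and β to the C4 ketone. Base can open ring C to the chalcone by retro-oxa-Michael reaction, and strong acid can ionise C2–O1 once ring B carries free 2'- and 4'-hydroxyls; either process racemises it. The four phenols must be unmasked at the end without strong base, and each prenyl group sits ortho to a phenol and cyclises to a dimethylchroman under forcing acid. Ring A poses a regiochemical problem as well: a chalcone from a C-prenylated phloroglucinol ketone can close through either ortho-hydroxyl, giving the 6- or the 8-prenyl isomer. The strategy reads ring C as the chain O1–C2–C3–C4(=O) bridging the adjacent ring A carbons C8a and C4a. Detached from ring A, that chain is a 4-aryloxetan-2-one, and the flavanone is this β-lactone with two aryne carbons placed into its acyl C4–O1 bond. The ring A partner is then a 3,5-dialkoxy-4-prenylbenzyne, whose polarisation, and not a choice between two hydroxyls, places the prenyl group at C6.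

## Retrosynthetic reasoning

Target 26 is traced back to its bis(methoxymethyl) ether 25 and then to the diacetate 24. Only O–C bonds of protecting groups are cut. Acetal ethers on ring A survive the organolithium chemistry that builds the aryne precursor and supply the 3-alkoxy group that polarises the aryne. Acetates make ring B a poor donor, which the β-lactone and the key step both need. Forward, the acetates go first under near-neutral solvolysis, so that no base meets the flavanone, and the acetals last under dilute acid.

Compound 24 is cut at O1–C8a and at C4–C4a. This removes both ring A bonds of ring C at once and leaves the whole C2–C3–C4 chain, with the stereocentre, in the (4S)-β-lactone 21. The other fragment is aryne 22, stored as the ortho-silylaryl triflate 14. Cutting here, and not at O1–C2 or C2–C3, means the stereocentre is made beforehand in a small molecule and no bond to it is formed or broken when the halves are joined. It also turns the 6- versus 8-prenyl question into the regiochemistry of a 3-alkoxyaryne. The forward reaction must make the ring oxygen of 21 add to the aryne carbon remote from the alkoxy group, and then let the aryl anion take the acyl carbon so that the four-membered ring grows into ring C.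

Lactone 21 is cut across its ring at C2–C3 and O1–C4 into aldehyde 18 and ketene 20, generated from acetyl chloride 19. This is the shortest access to an enantioenriched 4-aryl-β-lactone: one catalytic step from an aldehyde. The forward cycloaddition must deliver the two-carbon unit to one face of the aldehyde under catalyst control.

Aldehyde 18 is cut at the aryl–CH2 bond of its prenyl group, giving aryl bromide 16 and the allylic stannane 17. Bromide 16 is the diacetate of the commercial bromo aldehyde 15. A neutral cross-coupling is chosen because the aldehyde and the aryl esters must survive, and the bromine of 15 already marks the right carbon.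

Triflate 14 is cut at O–S and at C–Si, by way of silylphenol 13 and carbamate 12, back to carbamate 8 and phenol 7. The silicon must sit between the phenol oxygen and a methoxymethoxy group, and a carbamate on that oxygen directs metalation exactly there. Phenol 7 has a mirror plane through C1 and C4, so its two ortho positions are identical and only one product can form.

Phenol 7 is cut at the aryl–CH2 bond of its prenyl group, giving silyl ether 3 (prenylated as 6) and prenyl bromide 4. Compound 3 comes from phloroglucinol 1 through bis-ether 2. The carbon between the two methoxymethoxy groups of 3 is the most acidic ring position, and the bulky silyl ether on the third oxygen does not direct. Deprotonation and alkylation therefore place the prenyl group para to the future triflate oxygen. The only unselective event of the route is the first, the statistical double etherification of 1, accepted because it is run on the cheapest material.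

## Alternatives that were turned down

Alternative 1: C2–C3 made by carbenoid C–H insertion.
- **Disconnection and key step:** the C2–C3 bond is cut. In the diazomethyl ketone A2, ring A carries the ring B unit as a benzyl ether on the C8a oxygen. A chiral dirhodium tetracarboxylate would decompose A2, and the carbenoid at C3 would insert into a benzylic C–H bond next to the ether oxygen. This gives the tetrakis(silyl ether) A1, closing ring C and creating C2 in one event.
- **For:** the aromatic halves are joined by a simple ether synthesis and no strained intermediate is needed. The stereocentre arises catalytically in the ring-forming step, which on paper is more economical than making it separately, as the chosen route does.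
- **Against:** the carbenoid is acceptor-only, for which six-membered C–H insertion is slow and enantiocontrol is weak. The ether oxygen lies in a five-membered relationship to the carbenoid carbon, so ylide formation followed by a Stevens benzyl shift is the expected faster course. Two trisubstituted alkenes and two electron-rich arenes offer cyclopropanation and Buchner-type addition as further exits. The diazoketone must also be built on a di-ortho-substituted benzoic acid.
- **Comparison:** the chosen strategy keeps its unproven step free of any stereochemical task and of chemoselectivity problems at the prenyl groups. The price is a strained precursor and one separate asymmetric step.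

Alternative 2: ring A made last by Claisen cyclisation.
- **Disconnection and key step:** the C4a–C5 bond is cut and ring A is unravelled into a ketoester chain. In the dihydropyranone A4, C8a carries the chain C8–C7(=O)–C6(prenyl)–C5 ester. A magnesium alkoxide would form the extended enolate, C4a would attack the ester carbon, and aromatisation would give the bis(methoxymethyl) ether A3.
- **For:** it is stronger than the chosen route on two points. The prenyl group is fixed at C6 by the carbon chain itself, and the 5- and 7-hydroxyls appear free, so ring A needs no protecting groups and one deprotection is saved.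
- **Against:** A4 is an acid- and base-sensitive tricarbonyl compound. Its enantioselective construction (the C2 stereocentre in a six-membered heterocycle plus a C-prenylated ketoester chain) would need a much longer linear sequence. Under alkoxide the dihydropyranone can enolise at C3 and expel O1, which destroys the stereocentre before ring A exists. Such a chain can also close in the aldol sense or acylate on oxygen.
- **Comparison:** the chosen strategy gives up the protecting-group economy. In return it takes both aromatic rings from cheap aromatics and exposes the stereocentre to no enolising base until the product has formed.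

Alternative 3: ether first, then anionic cycloacylation.
- **Disconnection and key step:** C4–C4a is cut last and O1–C2 before it. The (S)-β-aryloxy Weinreb amide A6, an aryl iodide, would undergo iodine–magnesium exchange with an isopropylmagnesium halide–lithium chloride reagent. The arylmagnesium at C4a would attack the amide carbonyl and give the tetrakis(methoxymethyl) ether A5.
- **For:** every step is of a well-established type, and the amide stops the addition at the ketone. The phenol that provides ring A is symmetric, so no regiochemical question arises, and one kind of protecting group comes off in one step. On predictability of the ring closure it is stronger than the chosen route.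
- **Against:** O1–C2 must be made by displacement (Mitsunobu or SN2) at a benzylic carbinol bearing a 2,4-dialkoxyphenyl group. That centre ionises and eliminates easily, so configuration is most at risk exactly where it is installed. The β-aryloxy amide can lose phenoxide by elimination under the basic exchange conditions, and exchange on so electron-rich an arene is slow. Joining the halves takes three operations (iodination, etherification, cyclisation) where the chosen route uses one.
- **Comparison:** in place of that reliability, the chosen strategy forms both ring bonds in one step in which C2–O1 is never made or broken, and keeps ring B electron-poor through the sensitive stages.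

Key step: step 11

Assumption: the sense of induction in step 10 is assigned by analogy with the quinine and quinidine catalyst families; O-trimethylsilylquinidine is taken to give the (4S) lactone, and O-trimethylsilylquinine replaces it if the (4R) lactone is found.

## Route

Step 1
Reactants: 1 phloroglucinol (benzene-1,3,5-triol)
Product: 2 3,5-bis(methoxymethoxy)phenol
Conditions: MOMCl (2.0 equiv), i-Pr2NEt (2.2 equiv), CH2Cl2/DMF, 0 °C → rt; chromatography
Reagents that add atoms: chloromethyl methyl ether, COCCl
Why: O-alkylation of phenols with a chloromethyl ether (Williamson-type acetal ether formation); the three hydroxyls are equivalent, so two equivalents should make the bis-ether the main component of a statistical mixture, separable from mono- and tris-ether, and the mono-ether can be resubmitted.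

Step 2
Reactants: 2 3,5-bis(methoxymethoxy)phenol
Product: 3 [3,5-bis(methoxymethoxy)phenoxy]tri(propan-2-yl)silane
Conditions: TIPSCl, imidazole, DMF, rt
Reagents that add atoms: chlorotri(propan-2-yl)silane, CC(C)[Si](Cl)(C(C)C)C(C)C
Why: Silyl ether formation; the bulky triisopropylsilyl group masks the third oxygen as a base-stable, non-directing substituent so that the next metalation goes between the two acetal ethers.

Step 3
Reactants: 3 [3,5-bis(methoxymethoxy)phenoxy]tri(propan-2-yl)silane; 4 1-bromo-3-methylbut-2-ene (prenyl bromide)
Product: 6 [3,5-bis(methoxymethoxy)-4-(3-methylbut-2-en-1-yl)phenoxy]tri(propan-2-yl)silane, via aryllithium 5 (not isolated)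
Conditions: n-BuLi, TMEDA, THF, 0 °C; then CuBr·SMe2 (10 mol %), 4, −78 °C → rt
Reagents that add atoms: none
Why: Directed ortho-metalation at the carbon flanked by two methoxymethoxy groups, then copper-catalysed alkylation of the aryl metal by the allylic bromide, which favours attack at the CH2 terminus and so gives the linear prenyl group.

Step 4
Reactants: 6 [3,5-bis(methoxymethoxy)-4-(3-methylbut-2-en-1-yl)phenoxy]tri(propan-2-yl)silane
Product: 7 3,5-bis(methoxymethoxy)-4-(3-methylbut-2-en-1-yl)phenol
Conditions: Bu4NF, THF, 0 °C; aq. NH4Cl
Reagents that add atoms: none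
Why: Fluoride-induced cleavage of the aryl silyl ether; acetal ethers and the alkene are inert to fluoride.

Step 5
Reactants: 7 3,5-bis(methoxymethoxy)-4-(3-methylbut-2-en-1-yl)phenol
Product: 8 3,5-bis(methoxymethoxy)-4-(3-methylbut-2-en-1-yl)phenyl N-(propan-2-yl)carbamate
Conditions: i-PrNCO, Et3N (cat.), CH2Cl2, rt
Reagents that add atoms: isopropyl isocyanate, CC(C)N=C=O
Why: Addition of the phenol to an isocyanate (carbamoylation); the N–H carbamate is a strong ortho-directing group that can later be removed under mild base by elimination.

Step 6
Reactants: 8 3,5-bis(methoxymethoxy)-4-(3-methylbut-2-en-1-yl)phenyl N-(propan-2-yl)carbamate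
Product: 12 3,5-bis(methoxymethoxy)-4-(3-methylbut-2-en-1-yl)-2-(trimethylsilyl)phenyl N-(propan-2-yl)carbamate, via N-TBS carbamate 9 (not isolated), via ortho-lithio carbamate 10 (not isolated), via N-TBS ortho-silyl carbamate 11 (not isolated)
Conditions: TBSOTf (1.05 equiv), TMEDA, Et2O, 0 °C → rt; n-BuLi, TMEDA, −78 °C; TMSCl, −78 °C → rt; aq. NH4Cl
Reagents that add atoms: chlorotrimethylsilane, C[Si](C)(C)Cl; tert-butyldimethylsilyl trifluoromethanesulfonate, CC(C)(C)[Si](C)(C)OS(=O)(=O)C(F)(F)F (its silicon is carried only by 9 to 11)
Why: Carbamate-directed ortho-metalation after in situ N-silylation, with silyl chloride quench; the only ring C–H bonds are the two equivalent ones flanked by the carbamate oxygen and an acetal ether, where both groups cooperate. The low temperature is meant to keep metalation kinetic and to suppress acyl migration, and the N–Si bond is hydrolysed on work-up.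

Step 7
Reactants: 12 3,5-bis(methoxymethoxy)-4-(3-methylbut-2-en-1-yl)-2-(trimethylsilyl)phenyl N-(propan-2-yl)carbamate
Product: 14 3,5-bis(methoxymethoxy)-4-(3-methylbut-2-en-1-yl)-2-(trimethylsilyl)phenyl trifluoromethanesulfonate, via silylphenol 13 (not isolated)
Conditions: Et2NH, DBU, MeCN, 40 °C; then PhNTf2, rt
Reagents that add atoms: 1,1,1-trifluoro-N-phenyl-N-(trifluoromethylsulfonyl)methanesulfonamide, O=S(=O)(N(c1ccccc1)S(=O)(=O)C(F)(F)F)C(F)(F)F
Why: E1cB cleavage of the N–H carbamate (the isocyanate is trapped by the amine), then O-sulfonylation of the phenoxide with a mild triflyl donor in the same flask; neither stage is acidic or electrophilic enough to touch the acetals or the alkene.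

Step 8
Reactants: 15 5-bromo-2,4-dihydroxybenzaldehyde
Product: 16 4-bromo-6-formyl-1,3-phenylene diacetate (5-bromo-2,4-diacetoxybenzaldehyde)
Conditions: Ac2O, pyridine, DMAP (cat.), CH2Cl2, 0 °C → rt
Reagents that add atoms: acetic anhydride, CC(=O)OC(C)=O
Why: Acylation of both phenols; the acetates make ring B electron-poor for the lactone and the key step, activate the bromide toward oxidative addition, and are removable without strong base.

Step 9
Reactants: 16 4-bromo-6-formyl-1,3-phenylene diacetate; 17 tributyl(3-methylbut-2-en-1-yl)stannane
Product: 18 4-formyl-6-(3-methylbut-2-en-1-yl)-1,3-phenylene diacetate (2,4-diacetoxy-5-prenylbenzaldehyde)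
Conditions: Pd(PPh3)4 (5 mol %), toluene, 100 °C
Reagents that add atoms: none
Why: Stille coupling of an aryl bromide with an allylic stannane under neutral conditions that tolerate the aldehyde and aryl esters; reductive elimination at the less substituted allyl terminus should give the linear prenyl arene.

Step 10
Reactants: 18 4-formyl-6-(3-methylbut-2-en-1-yl)-1,3-phenylene diacetate; 19 acetyl chloride
Product: 21 (4S)-4-[2,4-diacetoxy-5-(3-methylbut-2-en-1-yl)phenyl]oxetan-2-one, via ketene 20 (not isolated)
Conditions: O-trimethylsilylquinidine (10 mol %), LiClO4, i-Pr2NEt, CH2Cl2/Et2O, −78 °C, slow addition of 19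
Reagents that add atoms: none
Why: Catalytic asymmetric ketene–aldehyde [2+2] cycloaddition in its acyl halide–aldehyde cyclocondensation form: the base turns 19 into ketene 20, the alkaloid adds to give a chiral ammonium enolate that attacks the LiClO4-activated aldehyde, and the aldolate closes onto the acylammonium. The new stereocentre (C4 of the lactone, later C2) is set by catalyst control over the aldehyde face, and the acetates should keep the aryl group electron-poor enough for the lactone to be handled without decarboxylation.

Step 11
Reactants: 21 (4S)-4-[2,4-diacetoxy-5-(3-methylbut-2-en-1-yl)phenyl]oxetan-2-one; 14 3,5-bis(methoxymethoxy)-4-(3-methylbut-2-en-1-yl)-2-(trimethylsilyl)phenyl trifluoromethanesulfonate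
Product: 24 (2S)-2-[2,4-diacetoxy-5-(3-methylbut-2-en-1-yl)phenyl]-5,7-bis(methoxymethoxy)-6-(3-methylbut-2-en-1-yl)-2,3-dihydro-4H-chromen-4-one, via aryne 22 (not isolated), via zwitterion 23 (not isolated)
Conditions: 14 (1.3 equiv), CsF (3 equiv), MeCN/toluene 1:3, 0 °C → rt
Reagents that add atoms: none
Why: Proposed new method: fluoride attacks the silicon of 14 and loss of triflate releases aryne 22; the ring oxygen of 21, whose lone pairs are less tied up in ester resonance than in an unstrained ester, adds to the aryne carbon remote from the C5 methoxymethoxy group, the site at which a 3-alkoxyaryne is attacked for inductive reasons, and gives zwitterion 23. The aryl anion at C4a then adds to the adjacent acyl carbon in a 4-exo-trig sense, and the fused four-membered adduct collapses at once by cleavage of the strained C4–O1 bond, so ring C is closed by a two-atom ring expansion of the oxetanone with O1–C8a and C4–C4a as the new bonds. The closest known reaction types are aryne insertion into the N–C(=O) bond of amides and ureas, into the C–C(=O) bond of β-ketoesters and into the acyl C–O bond of carboxylates to give ortho-hydroxyaryl ketones, and the opening of cyclic ethers through aryloxonium ions; insertion into a lactone C–O bond is without precedent. No stereocentre is created: neither C2–O1 nor C2–C3 is broken, so the (S) configuration of 21 should pass unchanged into 24. Three selectivities are needed: regiochemistry on the aryne, secured by the C5 alkoxy group; ring oxygen versus carbonyl oxygen, which nothing in the substrate secures and which is the open question, since attack through the carbonyl oxygen would be followed by opening at benzylic C2 and loss of configuration; and acyl capture ahead of ionisation at C2 or decarboxylation, favoured by the two acetates that make ring B a poor cation-stabilising group. The prenyl double bonds are expected to be slower ene partners for the aryne than the lactone.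

Step 12
Reactants: 24 (2S)-2-[2,4-diacetoxy-5-(3-methylbut-2-en-1-yl)phenyl]-5,7-bis(methoxymethoxy)-6-(3-methylbut-2-en-1-yl)-2,3-dihydro-4H-chromen-4-one
Product: 25 (2S)-2-[2,4-dihydroxy-5-(3-methylbut-2-en-1-yl)phenyl]-5,7-bis(methoxymethoxy)-6-(3-methylbut-2-en-1-yl)-2,3-dihydro-4H-chromen-4-one
Conditions: NH4OAc, MeOH/H2O 4:1, rt
Reagents that add atoms: none
Why: Mild solvolysis (transesterification) of aryl acetates promoted by NH4OAc; the medium is close to neutral, so ring C should not open to the chalcone, and the acetal ethers are untouched.

Step 13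
Reactants: 25 (2S)-2-[2,4-dihydroxy-5-(3-methylbut-2-en-1-yl)phenyl]-5,7-bis(methoxymethoxy)-6-(3-methylbut-2-en-1-yl)-2,3-dihydro-4H-chromen-4-one
Product: 26 (2S)-2-[2,4-dihydroxy-5-(3-methylbut-2-en-1-yl)phenyl]-5,7-dihydroxy-6-(3-methylbut-2-en-1-yl)-2,3-dihydro-4H-chromen-4-one
Conditions: HCl (1 M) in MeOH, 40 °C; NaHCO3 quench at full conversion
Reagents that add atoms: none
Why: Acid-catalysed acetal exchange removes both methoxymethyl ethers as the formaldehyde acetal of the solvent; dilute acid and moderate temperature are chosen to stay below the threshold for cyclisation of a phenol onto the neighbouring prenyl group, and C2 is not epimerised by acid of this strength.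

## Compound list

1 | benzene-1,3,5-triol (phloroglucinol) | Oc1cc(O)cc(O)c1 | starting material
2 | 3,5-bis(methoxymethoxy)phenol | COCOc1cc(O)cc(OCOC)c1 | intermediate
3 | [3,5-bis(methoxymethoxy)phenoxy]tri(propan-2-yl)silane | COCOc1cc(OCOC)cc(O[Si](C(C)C)(C(C)C)C(C)C)c1 | intermediate
4 | 1-bromo-3-methylbut-2-ene (prenyl bromide) | CC(C)=CCBr | starting material
5 | [2,6-bis(methoxymethoxy)-4-(triisopropylsilyloxy)phenyl]lithium | COCOc1cc(O[Si](C(C)C)(C(C)C)C(C)C)cc(OCOC)c1[Li] | intermediate (not isolated)
6 | [3,5-bis(methoxymethoxy)-4-(3-methylbut-2-en-1-yl)phenoxy]tri(propan-2-yl)silane | CC(C)=CCc1c(OCOC)cc(O[Si](C(C)C)(C(C)C)C(C)C)cc1OCOC | intermediate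
7 | 3,5-bis(methoxymethoxy)-4-(3-methylbut-2-en-1-yl)phenol | CC(C)=CCc1c(OCOC)cc(O)cc1OCOC | intermediate
8 | 3,5-bis(methoxymethoxy)-4-(3-methylbut-2-en-1-yl)phenyl N-(propan-2-yl)carbamate | CC(C)NC(=O)Oc1cc(OCOC)c(CC=C(C)C)c(OCOC)c1 | intermediate
9 | N-(tert-butyldimethylsilyl) derivative of carbamate 8 | CC(C)N([Si](C)(C)C(C)(C)C)C(=O)Oc1cc(OCOC)c(CC=C(C)C)c(OCOC)c1 | intermediate (not isolated)
10 | 2-lithio derivative of 9 (lithium between the carbamate oxygen and a methoxymethoxy group) | CC(C)N([Si](C)(C)C(C)(C)C)C(=O)Oc1cc(OCOC)c(CC=C(C)C)c(OCOC)c1[Li] | intermediate (not isolated)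
11 | N-(tert-butyldimethylsilyl) derivative of carbamate 12 | CC(C)N([Si](C)(C)C(C)(C)C)C(=O)Oc1cc(OCOC)c(CC=C(C)C)c(OCOC)c1[Si](C)(C)C | intermediate (not isolated)
12 | 3,5-bis(methoxymethoxy)-4-(3-methylbut-2-en-1-yl)-2-(trimethylsilyl)phenyl N-(propan-2-yl)carbamate | CC(C)NC(=O)Oc1cc(OCOC)c(CC=C(C)C)c(OCOC)c1[Si](C)(C)C | intermediate
13 | 3,5-bis(methoxymethoxy)-4-(3-methylbut-2-en-1-yl)-2-(trimethylsilyl)phenol | CC(C)=CCc1c(OCOC)cc(O)c([Si](C)(C)C)c1OCOC | intermediate (not isolated)
14 | 3,5-bis(methoxymethoxy)-4-(3-methylbut-2-en-1-yl)-2-(trimethylsilyl)phenyl trifluoromethanesulfonate | CC(C)=CCc1c(OCOC)cc(OS(=O)(=O)C(F)(F)F)c([Si](C)(C)C)c1OCOC | intermediate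
15 | 5-bromo-2,4-dihydroxybenzaldehyde | O=Cc1cc(Br)c(O)cc1O | starting material
16 | 4-bromo-6-formyl-1,3-phenylene diacetate | CC(=O)Oc1cc(OC(C)=O)c(C=O)cc1Br | intermediate
17 | tributyl(3-methylbut-2-en-1-yl)stannane | CCCC[Sn](CCCC)(CCCC)CC=C(C)C | starting material
18 | 4-formyl-6-(3-methylbut-2-en-1-yl)-1,3-phenylene diacetate | CC(C)=CCc1cc(C=O)c(OC(C)=O)cc1OC(C)=O | intermediate
19 | acetyl chloride | CC(=O)Cl | starting material
20 | ketene | C=C=O | intermediate (not isolated)
21 | (4S)-4-[2,4-diacetoxy-5-(3-methylbut-2-en-1-yl)phenyl]oxetan-2-one | CC(C)=CCc1cc([C@@H]2CC(=O)O2)c(OC(C)=O)cc1OC(C)=O | intermediate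
22 | 3,5-bis(methoxymethoxy)-4-(3-methylbut-2-en-1-yl)benzyne (1,2-didehydrobenzene) | COCOC1=C(CC=C(C)C)C(OCOC)=CC#C1 | intermediate (not isolated)
23 | O-aryl oxetanonium aryl anion zwitterion (O1 bonded to C2, C4 and C8a; carbanion at C4a) | CC(C)=CCc1cc([C@@H]2CC(=O)[O+]2c2cc(OCOC)c(CC=C(C)C)c(OCOC)[c-]2)c(OC(C)=O)cc1OC(C)=O | intermediate (not isolated)
24 | (2S)-2-[2,4-diacetoxy-5-(3-methylbut-2-en-1-yl)phenyl]-5,7-bis(methoxymethoxy)-6-(3-methylbut-2-en-1-yl)-2,3-dihydro-4H-chromen-4-one | CC(C)=CCc1cc([C@@H]2CC(=O)c3c(cc(OCOC)c(CC=C(C)C)c3OCOC)O2)c(OC(C)=O)cc1OC(C)=O | intermediate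
25 | (2S)-2-[2,4-dihydroxy-5-(3-methylbut-2-en-1-yl)phenyl]-5,7-bis(methoxymethoxy)-6-(3-methylbut-2-en-1-yl)-2,3-dihydro-4H-chromen-4-one | CC(C)=CCc1cc([C@@H]2CC(=O)c3c(cc(OCOC)c(CC=C(C)C)c3OCOC)O2)c(O)cc1O | intermediate
26 | (2S)-2-[2,4-dihydroxy-5-(3-methylbut-2-en-1-yl)phenyl]-5,7-dihydroxy-6-(3-methylbut-2-en-1-yl)-2,3-dihydro-4H-chromen-4-one | CC(C)=CCc1cc([C@@H]2CC(=O)c3c(cc(O)c(CC=C(C)C)c3O)O2)c(O)cc1O | target

## Step count and least certain steps

Total step count: 13. Longest linear sequence: 10 steps (steps 1 to 7, then 11 to 13).

**Step 11 (the proposed new method).**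
- What may go wrong: addition of the aryne to the carbonyl oxygen of the lactone instead of the ring oxygen, followed by opening at benzylic C2 with loss of configuration, or decarboxylation. Also possible are an ene reaction of the aryne with a prenyl double bond, fluoride-induced acyl transfer from the aryl acetates, and slow base-induced opening of ring C in the product.
- Fallback, from 18 and 14, returning at 24, by known chemistry:
  - Wittig olefination of 18 with allyl (triphenylphosphoranylidene)acetate would give the allyl cinnamate F1.
  - Deallylation with Pd(PPh3)4 and PhSiH3 would give the cinnamic acid F2.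
  - F2 and 14 with CsF in hot THF would undergo the known aryne insertion into the acyl C–O bond of a carboxylic acid, with the same aryne regiochemistry. This gives the 2'-hydroxychalcone F3, whose phenoxide closes by oxa-Michael addition to the racemic flavanone F4 (re-acetylation with Ac2O and pyridine if acyl transfer has occurred).
  - Kinetic resolution of F4 by Noyori–Ikariya transfer hydrogenation with RuCl(p-cymene)[(R,R)-TsDPEN] and HCO2H/Et3N is expected to reduce the (2R) enantiomer to the cis-flavan-4-ol F5 and leave (2S)-24.
  - This fallback keeps at most half of the material.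

**Step 10.**
- What may go wrong: poor or reversed facial selectivity with an ortho-acetoxy aryl aldehyde; migration of the ortho-acetyl group to the aldolate oxygen before ring closure; decarboxylation of the lactone on purification.
- Fallback, from 18, returning at 21:
  - Roskamp homologation of 18 with allyl diazoacetate and NbCl5 (cat.) would give the β-keto ester F6.
  - Transfer hydrogenation with RuCl(p-cymene)[(S,S)-TsDPEN] and HCO2H/Et3N is expected to give the (S)-β-hydroxy ester F7.
  - Pd(PPh3)4 and PhSiH3 would free the β-hydroxy acid F8.
  - Carboxyl activation with PhSO2Cl in pyridine at 0 °C would close 21 with retention at the carbinol carbon.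

**Step 6.**
- What may go wrong: deprotonation at the benzylic–allylic CH2 of the prenyl group, which is flanked by two coordinating acetal ethers, in competition with ring metalation; attack of the silyl triflate on an acetal ether; acyl migration of the carbamate.
- Fallback, from 7, returning at 13 and then 14:
  - Bromination of 7 with NBS (1.0 equiv, CH2Cl2, −78 °C) would give the ortho-bromophenol F9.
  - O-silylation with hexamethyldisilazane would give the silyl ether F10.
  - n-BuLi at −78 °C would bring about bromine–lithium exchange, which is faster than any deprotonation, and a retro-Brook 1,3-shift of silicon from oxygen to carbon. This gives the lithium salt of 13, which is triflated with PhNTf2 in the same flask to 14.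

**Step 9.**
- What may go wrong: transfer of the allylic group with allylic transposition, giving the 1,1-dimethylallyl isomer, or allyl transfer to the aldehyde carbonyl.
- Fallback, from 15, returning at 18:
  - Suzuki–Miyaura coupling of unprotected 15 with 4,4,5,5-tetramethyl-2-(3-methylbut-2-en-1-yl)-1,3,2-dioxaborolane, PdCl2(IPent)(3-chloropyridine) and aq. KOH in THF would give 2,4-dihydroxy-5-(3-methylbut-2-en-1-yl)benzaldehyde F11. This catalyst type couples at the CH2 terminus, and the aldehyde of the bis-phenoxide is a poor acceptor for allylboration.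
  - Acetylation as in step 8 would then give 18.

**Step 13.**
- What may go wrong: acid-promoted cyclisation of a phenol onto the neighbouring prenyl double bond, or ionisation at C2 once ring B is a free resorcinol.
- Fallback, from 25, returning at 26:
  - Me3SiOTf with 2,2'-bipyridyl in CH2Cl2 at 0 °C would exchange the aryl methoxymethyl ethers for silyl ethers without Brønsted acid and silylate the free phenols, giving the tetrakis(trimethylsilyl) ether F12.
  - Water would hydrolyse F12 to 26 on work-up.

## Further compounds

F1 | step 11 | prop-2-en-1-yl (2E)-3-[2,4-diacetoxy-5-(3-methylbut-2-en-1-yl)phenyl]prop-2-enoate | C=CCOC(=O)/C=C/c1cc(CC=C(C)C)c(OC(C)=O)cc1OC(C)=O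
F2 | step 11 | (2E)-3-[2,4-diacetoxy-5-(3-methylbut-2-en-1-yl)phenyl]prop-2-enoic acid | OC(=O)/C=C/c1cc(CC=C(C)C)c(OC(C)=O)cc1OC(C)=O
F3 | step 11 | (2E)-3-[2,4-diacetoxy-5-(3-methylbut-2-en-1-yl)phenyl]-1-[2-hydroxy-4,6-bis(methoxymethoxy)-5-(3-methylbut-2-en-1-yl)phenyl]prop-2-en-1-one | CC(C)=CCc1cc(/C=C/C(=O)c2c(O)cc(OCOC)c(CC=C(C)C)c2OCOC)c(OC(C)=O)cc1OC(C)=O
F4 | step 11 | racemic 2-[2,4-diacetoxy-5-(3-methylbut-2-en-1-yl)phenyl]-5,7-bis(methoxymethoxy)-6-(3-methylbut-2-en-1-yl)-2,3-dihydro-4H-chromen-4-one | CC(C)=CCc1cc(C2CC(=O)c3c(cc(OCOC)c(CC=C(C)C)c3OCOC)O2)c(OC(C)=O)cc1OC(C)=O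
F5 | step 11 | (2R,4R)-2-[2,4-diacetoxy-5-(3-methylbut-2-en-1-yl)phenyl]-5,7-bis(methoxymethoxy)-6-(3-methylbut-2-en-1-yl)-3,4-dihydro-2H-chromen-4-ol (2,4-cis) | CC(C)=CCc1cc([C@H]2C[C@@H](O)c3c(cc(OCOC)c(CC=C(C)C)c3OCOC)O2)c(OC(C)=O)cc1OC(C)=O
F6 | step 10 | prop-2-en-1-yl 3-[2,4-diacetoxy-5-(3-methylbut-2-en-1-yl)phenyl]-3-oxopropanoate | C=CCOC(=O)CC(=O)c1cc(CC=C(C)C)c(OC(C)=O)cc1OC(C)=O
F7 | step 10 | prop-2-en-1-yl (3S)-3-[2,4-diacetoxy-5-(3-methylbut-2-en-1-yl)phenyl]-3-hydroxypropanoate | C=CCOC(=O)C[C@H](O)c1cc(CC=C(C)C)c(OC(C)=O)cc1OC(C)=O
F8 | step 10 | (3S)-3-[2,4-diacetoxy-5-(3-methylbut-2-en-1-yl)phenyl]-3-hydroxypropanoic acid | OC(=O)C[C@H](O)c1cc(CC=C(C)C)c(OC(C)=O)cc1OC(C)=O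
F9 | step 6 | 2-bromo-3,5-bis(methoxymethoxy)-4-(3-methylbut-2-en-1-yl)phenol | CC(C)=CCc1c(OCOC)cc(O)c(Br)c1OCOC
F10 | step 6 | [2-bromo-3,5-bis(methoxymethoxy)-4-(3-methylbut-2-en-1-yl)phenoxy]trimethylsilane | CC(C)=CCc1c(OCOC)cc(O[Si](C)(C)C)c(Br)c1OCOC
F11 | step 9 | 2,4-dihydroxy-5-(3-methylbut-2-en-1-yl)benzaldehyde | CC(C)=CCc1cc(C=O)c(O)cc1O
F12 | step 13 | (2S)-2-[2,4-bis(trimethylsilyloxy)-5-(3-methylbut-2-en-1-yl)phenyl]-6-(3-methylbut-2-en-1-yl)-5,7-bis(trimethylsilyloxy)-2,3-dihydro-4H-chromen-4-one | CC(C)=CCc1cc([C@@H]2CC(=O)c3c(cc(O[Si](C)(C)C)c(CC=C(C)C)c3O[Si](C)(C)C)O2)c(O[Si](C)(C)C)cc1O[Si](C)(C)C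
A1 | alternative 1 | (2S)-2-[2,4-bis(tert-butyldimethylsilyloxy)-5-(3-methylbut-2-en-1-yl)phenyl]-5,7-bis(tert-butyldimethylsilyloxy)-6-(3-methylbut-2-en-1-yl)-2,3-dihydro-4H-chromen-4-one | CC(C)=CCc1cc([C@@H]2CC(=O)c3c(cc(O[Si](C)(C)C(C)(C)C)c(CC=C(C)C)c3O[Si](C)(C)C(C)(C)C)O2)c(O[Si](C)(C)C(C)(C)C)cc1O[Si](C)(C)C(C)(C)C
A2 | alternative 1 | 1-[2-{[2,4-bis(tert-butyldimethylsilyloxy)-5-(3-methylbut-2-en-1-yl)phenyl]methoxy}-4,6-bis(tert-butyldimethylsilyloxy)-5-(3-methylbut-2-en-1-yl)phenyl]-2-diazoethan-1-one | CC(C)=CCc1cc(COc2cc(O[Si](C)(C)C(C)(C)C)c(CC=C(C)C)c(O[Si](C)(C)C(C)(C)C)c2C(=O)C=[N+]=[N-])c(O[Si](C)(C)C(C)(C)C)cc1O[Si](C)(C)C(C)(C)C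
A3 | alternative 2 | (2S)-2-[2,4-bis(methoxymethoxy)-5-(3-methylbut-2-en-1-yl)phenyl]-5,7-dihydroxy-6-(3-methylbut-2-en-1-yl)-2,3-dihydro-4H-chromen-4-one | CC(C)=CCc1cc([C@@H]2CC(=O)c3c(cc(O)c(CC=C(C)C)c3O)O2)c(OCOC)cc1OCOC
A4 | alternative 2 | methyl 4-{(2S)-2-[2,4-bis(methoxymethoxy)-5-(3-methylbut-2-en-1-yl)phenyl]-4-oxo-3,4-dihydro-2H-pyran-6-yl}-2-(3-methylbut-2-en-1-yl)-3-oxobutanoate (configuration at the ester-bearing carbon not defined) | COC(=O)C(CC=C(C)C)C(=O)CC1=CC(=O)C[C@@H](c2cc(CC=C(C)C)c(OCOC)cc2OCOC)O1
A5 | alternative 3 | (2S)-2-[2,4-bis(methoxymethoxy)-5-(3-methylbut-2-en-1-yl)phenyl]-5,7-bis(methoxymethoxy)-6-(3-methylbut-2-en-1-yl)-2,3-dihydro-4H-chromen-4-one | CC(C)=CCc1cc([C@@H]2CC(=O)c3c(cc(OCOC)c(CC=C(C)C)c3OCOC)O2)c(OCOC)cc1OCOC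
A6 | alternative 3 | (3S)-3-[2,4-bis(methoxymethoxy)-5-(3-methylbut-2-en-1-yl)phenyl]-3-[2-iodo-3,5-bis(methoxymethoxy)-4-(3-methylbut-2-en-1-yl)phenoxy]-N-methoxy-N-methylpropanamide | CON(C)C(=O)C[C@H](Oc1cc(OCOC)c(CC=C(C)C)c(OCOC)c1I)c1cc(CC=C(C)C)c(OCOC)cc1OCOC
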